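## Retrosynthetic overview

1. Target 16 ⇒ pyranone enone 13. In one flask the 2-pyranone is opened and re-closed by intramolecular Claisen condensation (ring A, chalcone 15), then a chiral thiourea closes ring C by oxa-Michael addition and sets C-2 as (S).
2. 13 ⇒ Weinreb enamide 9 + 4-methoxy-6-methyl-2H-pyran-2-one 10 (C-acylation of the lithiated methyl group; the pyranone supplies C-4a, C-5 to C-8a and the 7-OMe).
3. 9 ⇒ aldehyde 6 by Horner–Wadsworth–Emmons olefination.
4. 6 ⇒ veratraldehyde 1 + geranyl bromide 2 by amino-alkoxide-directed ortho-lithiation at C-2.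
5. Ring order: ring B is bought; the pyranone ring is bought and sacrificed; rings A and C are formed together in the last step.

In step 4 whichever thiourea pseudoenantiomer (quinidine- or quinine-derived) favours the (2S) product is used; analysis settles the choice, and nothing else depends on it.

Ar = 2-[(2E)-3,7-dimethylocta-2,6-dien-1-yl]-3,4-dimethoxyphenyl (2-geranyl-3,4-dimethoxyphenyl).

## Route

Step 1
Reactants: 1 3,4-dimethoxybenzaldehyde (veratraldehyde); 2 geranyl bromide, (2E)-1-bromo-3,7-dimethylocta-2,6-diene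
Product: 6 2-[(2E)-3,7-dimethylocta-2,6-dien-1-yl]-3,4-dimethoxybenzaldehyde, via lithium amino alkoxide 3 (not isolated), via C-2 aryllithium 4 (not isolated), via geranylated amino alkoxide 5 (not isolated)
Conditions: Me2NCH2CH2NHMe (1.1 equiv), n-BuLi (1.05 equiv), THF, −20 °C; 1; n-BuLi (3 equiv), −20 °C, 18 h; CuBr·SMe2 (10 mol %), 2 (3.5 equiv, also consumes the excess n-BuLi), −78 °C → rt; H2O
Reagents that add atoms: none
Why: Comins-type directed ortho-metalation, in which the in situ lithium α-amino alkoxide masks the aldehyde and, together with the 3-OMe group, directs n-BuLi to C-2, and the aryl copper species then displaces the primary allylic bromide in an SN2 sense so the (E)-geometry of 2 is kept; water releases the aldehyde.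

Step 2
Reactants: 6 2-geranyl-3,4-dimethoxybenzaldehyde; 7 diethyl {2-[methoxy(methyl)amino]-2-oxoethyl}phosphonate
Product: 9 (2E)-3-Ar-N-methoxy-N-methylprop-2-enamide, via sodium phosphonate carbanion 8 (not isolated)
Conditions: NaH (1.2 equiv), THF, 0 °C; then 6, 0 °C → rt
Reagents that add atoms: none
Why: Horner–Wadsworth–Emmons olefination with an amide-stabilised phosphonate gives the (E)-enamide and does not touch the two trisubstituted alkenes.

Step 3
Reactants: 9 (2E)-3-Ar-N-methoxy-N-methylprop-2-enamide; 10 4-methoxy-6-methyl-2H-pyran-2-one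
Product: 13 6-[(3E)-4-Ar-2-oxobut-3-en-1-yl]-4-methoxy-2H-pyran-2-one, via lithiated pyranone 11 (not isolated), via lithium tetrahedral adduct 12 (not isolated)
Conditions: 10 (2.2 equiv), LiN(iPr)2 (2.1 equiv), THF, −78 °C, 30 min; 9, −78 → −40 °C; AcOH, −78 °C
Reagents that add atoms: none
Why: Weinreb ketone synthesis (crossed Claisen-type acylation), in which the amide base deprotonates the C-6 methyl group to a vinylogous enolate that adds 1,2 to the amide, and the chelated tetrahedral adduct holds until the AcOH quench so the acidic product never meets the anion.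

Step 4
Reactants: 13 6-[(3E)-4-Ar-2-oxobut-3-en-1-yl]-4-methoxy-2H-pyran-2-one
Product: 16 (2S)-2-Ar-5-hydroxy-7-methoxy-2,3-dihydro-4H-chromen-4-one, via ring-opened triketide methyl ester 14 (not isolated), via chalcone 15 (not isolated)
Conditions: Mg(OMe)2 (3 equiv), MeOH, 65 °C, 3 h; AcOH (6 equiv), 0 °C; evaporate, toluene, filter under Ar; N-[3,5-bis(trifluoromethyl)phenyl]thiourea of 9-amino-9-deoxy-epi-quinidine or 9-amino-9-deoxy-epi-quinine (10 mol %, pseudoenantiomer selected for the drawn configuration), toluene, 0 °C → rt, 24–48 h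
Reagents that add atoms: none
Why: Proposed new method: methoxide opens the pyranone at C-2 to the (2E)-ester 14, whose magnesium-chelated C-6 carbanion attacks the ester carbon (intramolecular Claisen condensation, Dieckmann type) and aromatises to chalcone 15 (ring A); after neutralisation the bifunctional thiourea hydrogen-bonds the enone carbonyl while its quinuclidine nitrogen activates one of the two equivalent phenols, so the 6-endo oxa-Michael addition closes ring C on one alkene face and sets C-2 as (S); the closest known reactions are the Mg(OMe)2 conversion of 6-(2-oxoalkyl)-4-methoxypyran-2-ones into acylphloroglucinols and the cinchona-thiourea-catalysed asymmetric cyclisation of 2'-hydroxychalcones to flavanones, here joined in one flask.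

## Compound list

1 | 3,4-dimethoxybenzaldehyde (veratraldehyde) | COc1ccc(C=O)cc1OC | starting material
2 | geranyl bromide, (2E)-1-bromo-3,7-dimethylocta-2,6-diene | BrC/C=C(\C)CCC=C(C)C | starting material
3 | lithium (3,4-dimethoxyphenyl){[2-(dimethylamino)ethyl](methyl)amino}methanolate, racemic at the carbinol carbon | COc1ccc(C(O[Li])N(C)CCN(C)C)cc1OC | intermediate
4 | C-2 lithiated derivative of 3 (lithium on the ring carbon between the carbinol carbon and the 3-OMe group) | COc1ccc(C(O[Li])N(C)CCN(C)C)c([Li])c1OC | intermediate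
5 | C-2 (E)-geranylated derivative of 3 | COc1ccc(C(O[Li])N(C)CCN(C)C)c(C/C=C(\C)CCC=C(C)C)c1OC | intermediate
6 | 2-[(2E)-3,7-dimethylocta-2,6-dien-1-yl]-3,4-dimethoxybenzaldehyde | COc1ccc(C=O)c(C/C=C(\C)CCC=C(C)C)c1OC | intermediate
7 | diethyl {2-[methoxy(methyl)amino]-2-oxoethyl}phosphonate | CCOP(=O)(OCC)CC(=O)N(C)OC | starting material
8 | sodium salt of 7 (carbanion at the P–CH–C=O carbon) | CCOP(=O)(OCC)[CH-]C(=O)N(C)OC.[Na+] | intermediate
9 | (2E)-3-{2-[(2E)-3,7-dimethylocta-2,6-dien-1-yl]-3,4-dimethoxyphenyl}-N-methoxy-N-methylprop-2-enamide | CON(C)C(=O)/C=C/c1ccc(OC)c(OC)c1C/C=C(\C)CCC=C(C)C | intermediate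
10 | 4-methoxy-6-methyl-2H-pyran-2-one | CC1=CC(OC)=CC(=O)O1 | starting material
11 | (4-methoxy-2-oxo-2H-pyran-6-yl)methyllithium | [Li]CC1=CC(OC)=CC(=O)O1 | intermediate
12 | lithium (3E)-4-Ar-2-[methoxy(methyl)amino]-1-(4-methoxy-2-oxo-2H-pyran-6-yl)but-3-en-2-olate, racemic at C-2 | CON(C)C(O[Li])(CC1=CC(OC)=CC(=O)O1)/C=C/c1ccc(OC)c(OC)c1C/C=C(\C)CCC=C(C)C | intermediate
13 | 6-[(3E)-4-{2-[(2E)-3,7-dimethylocta-2,6-dien-1-yl]-3,4-dimethoxyphenyl}-2-oxobut-3-en-1-yl]-4-methoxy-2H-pyran-2-one | COC1=CC(=O)OC(CC(=O)/C=C/c2ccc(OC)c(OC)c2C/C=C(\C)CCC=C(C)C)=C1 | intermediate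
14 | methyl (2E,8E)-9-{2-[(2E)-3,7-dimethylocta-2,6-dien-1-yl]-3,4-dimethoxyphenyl}-3-methoxy-5,7-dioxonona-2,8-dienoate (drawn as the triketo tautomer; present as its magnesium enolate) | COC(=O)/C=C(/OC)CC(=O)CC(=O)/C=C/c1ccc(OC)c(OC)c1C/C=C(\C)CCC=C(C)C | intermediate
15 | (2E)-1-(2,6-dihydroxy-4-methoxyphenyl)-3-{2-[(2E)-3,7-dimethylocta-2,6-dien-1-yl]-3,4-dimethoxyphenyl}prop-2-en-1-one | COc1cc(O)c(C(=O)/C=C/c2ccc(OC)c(OC)c2C/C=C(\C)CCC=C(C)C)c(O)c1 | intermediate
16 | (2S)-2-{2-[(2E)-3,7-dimethylocta-2,6-dien-1-yl]-3,4-dimethoxyphenyl}-5-hydroxy-7-methoxy-2,3-dihydro-4H-chromen-4-one | COc1cc(O)c2c(c1)O[C@H](c1ccc(OC)c(OC)c1C/C=C(\C)CCC=C(C)C)CC2=O | target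

## Step count and risks

Total steps: 4. Longest linear sequence: 4 (1 → 6 → 9 → 13 → 16).

Steps most likely to fail:

Step 4. The Claisen stage could give some racemic flavanone before the chiral catalyst is added, and the selectivity of the oxa-Michael closure for a chalcone with an ortho-substituted ring B is untested; 5-hydroxyflavanones also racemise in base, so the product is kept away from base and its ee is checked by chiral HPLC. Fallback: it sets out from 13, which is taken through the same Mg(OMe)2 stage and then heated with NaOAc in EtOH so that 15 closes without stereocontrol to the racemic flavanone F5. Kinetic resolution by asymmetric transfer hydrogenation (Cp*RhCl[(R,R)-TsDPEN] 1 mol %, HCO2H/Et3N, EtOAc, rt, stopped near 55 % conversion) reduces the (2R) enantiomer to the cis-(2R,4R)-flavan-4-ol F6. The unreacted (2S) ketone is separated by chromatography, and the fallback comes back to the route at 16.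

Step 3. The vinylogous enolate 11 may add 1,4 to the enamide, or the hindered conjugated amide may react slowly. Fallback: it sets out from 6, which is homologated by Wittig reaction with (triphenylphosphoranylidene)acetaldehyde (toluene, 80 °C) to the (2E)-3-Ar-prop-2-enal F3. 1,2-Addition of 11 (made as in step 3, THF, −78 °C) to this aldehyde gives the racemic allylic alcohol 6-[(3E)-4-Ar-2-hydroxybut-3-en-1-yl]-4-methoxy-2H-pyran-2-one F4. Oxidation of the allylic alcohol with MnO2 (CH2Cl2, rt) removes the carbinol centre, and the fallback comes back to the route at 13.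

Step 1. The aryl metal may attack geranyl bromide in an SN2' sense or be outrun by butylation of the bromide. Fallback: it sets out from 4, which is quenched with I2 instead of 2 to give the iodinated lithium amino alkoxide F1 and, after aqueous work-up, 2-iodo-3,4-dimethoxybenzaldehyde F2. Stille coupling of F2 with tributyl[(2E)-3,7-dimethylocta-2,6-dien-1-yl]stannane (zerovalent palladium catalyst Pd(PPh3)4, CuI, DMF, 80 °C) joins the ring to the tin-bearing CH2 carbon, and the fallback comes back to the route at 6.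

## Further compounds

F1 | step 1 | lithium (2-iodo-3,4-dimethoxyphenyl){[2-(dimethylamino)ethyl](methyl)amino}methanolate, racemic at the carbinol carbon | COc1ccc(C(O[Li])N(C)CCN(C)C)c(I)c1OC
F2 | step 1 | 2-iodo-3,4-dimethoxybenzaldehyde | COc1ccc(C=O)c(I)c1OC
F3 | step 3 | (2E)-3-{2-[(2E)-3,7-dimethylocta-2,6-dien-1-yl]-3,4-dimethoxyphenyl}prop-2-enal | O=C/C=C/c1ccc(OC)c(OC)c1C/C=C(\C)CCC=C(C)C
F4 | step 3 | 6-[(3E)-4-{2-[(2E)-3,7-dimethylocta-2,6-dien-1-yl]-3,4-dimethoxyphenyl}-2-hydroxybut-3-en-1-yl]-4-methoxy-2H-pyran-2-one, racemic at the carbinol carbon | COC1=CC(=O)OC(CC(O)/C=C/c2ccc(OC)c(OC)c2C/C=C(\C)CCC=C(C)C)=C1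
F5 | step 4 | racemic 2-{2-[(2E)-3,7-dimethylocta-2,6-dien-1-yl]-3,4-dimethoxyphenyl}-5-hydroxy-7-methoxy-2,3-dihydro-4H-chromen-4-one | COc1cc(O)c2c(c1)OC(c1ccc(OC)c(OC)c1C/C=C(\C)CCC=C(C)C)CC2=O
F6 | step 4 | (2R,4R)-2-{2-[(2E)-3,7-dimethylocta-2,6-dien-1-yl]-3,4-dimethoxyphenyl}-7-methoxy-3,4-dihydro-2H-chromene-4,5-diol (2,4-cis) | COc1cc(O)c2c(c1)O[C@@H](c1ccc(OC)c(OC)c1C/C=C(\C)CCC=C(C)C)C[C@H]2O
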